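**Plan**
- Retrosynthetic cuts: the lactone C12–O6 bond (back to a 1,4-diol), the oxirane oxygen (back to the Z-C4=C5 olefin), then C4=C5 itself (ring-closing metathesis of a C6 vinyl carbinol with a C4 isopropenyl end); further back C1–C2 (thioester + alkylzinc), C5–C6 (vinyl addition), C11–C12 (lactone-enolate hydroxymethylation) and C7–C8 (Evans aldol).
- Enabling feature: the C4–C5 bond is the C–C edge of the oxirane fused to the ten-membered carbocycle (C1–C10) and lies next to the C6 carbinol. The retron is therefore a (Z)-cyclodec-2-en-1-ol: metathesis closes the ring there, and the C6–OH then delivers the epoxide oxygen.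
- Forward order: open chain first; a temporary γ-lactone on O8; the acyclic seco-diene; the ten-membered ring (RCM); the oxirane; last the γ-lactone on O6.
- Stereochemistry: C10 is bought ((R)-citramalic acid). C7/C8 come from an Evans syn-aldol and C6 from a Felkin–Anh vinyl addition. C11 comes from trans-alkylation of the temporary O8-lactone. Its carbonyl ends as C13 (CH2OAc) and its new hydroxymethyl ends as C12, which uses the local pseudo-symmetry at C7 (two carbinol arms) and C11 (two C1 arms). C4/C5 come from the Z-olefin and hydroxyl-directed epoxidation.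

Key step: step 21

Remark 1: the SMILES is read as the (4R,5S,6S,7R,8S,10R,11R) isomer, with a cis-fused oxirane (C3 and C6 cis, i.e. from a Z-olefin), a trans-fused lactone, and an (E)-2-methylbut-2-enoate (tiglate) on O8.
Remark 2: atom locants follow germacranolide numbering (ring C1–C10, C1 = ketone, C10 = acetoxy carbon; C12 = lactone carbonyl; C13 = CH2OAc). In every intermediate each stereocentre has the spatial arrangement it has in 32; CIP letters change with the substituents, so the SMILES is authoritative.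

**Route**

Step 1
Reactants: 1 (R)-citramalic acid
Product: 2 (2R)-2-methylbutane-1,2,4-triol
Conditions: BH3·SMe2, B(OMe)3, THF, 0 → 23 °C; MeOH
Reagents that add atoms: none
Why: Borane reduction of both carboxylic acids to primary alcohols leaves the tertiary carbinol, and so the bought C10 stereocentre, untouched.

Step 2
Reactants: 2 (2R)-2-methylbutane-1,2,4-triol
Product: 3 2-[(4R)-2,2,4-trimethyl-1,3-dioxolan-4-yl]ethanol
Conditions: 2,2-dimethoxypropane, acetone, p-TsOH (cat.), 23 °C
Reagents that add atoms: 2,2-dimethoxypropane, COC(C)(C)OC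
Why: Thermodynamic ketalisation should select the five-membered dioxolane across the vicinal tertiary/primary diol and leave the C8 hydroxyl free.

Step 3
Reactants: 3 2-[(4R)-2,2,4-trimethyl-1,3-dioxolan-4-yl]ethanol
Product: 4 2-[(4R)-2,2,4-trimethyl-1,3-dioxolan-4-yl]acetaldehyde
Conditions: TEMPO (cat.), PhI(OAc)2, CH2Cl2, 23 °C
Reagents that add atoms: none
Why: Oxoammonium (TEMPO) oxidation stops at the aldehyde and is mild enough for the ketal.

Step 4
Reactants: 5 (4R)-4-benzyl-1,3-oxazolidin-2-one; 6 methyl 4-chloro-4-oxobutanoate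
Product: 7 methyl 4-[(4R)-4-benzyl-2-oxo-1,3-oxazolidin-3-yl]-4-oxobutanoate
Conditions: n-BuLi, THF, −78 °C; then 6
Reagents that add atoms: none
Why: N-acylation of the lithiated Evans auxiliary by the acid chloride.

Step 5
Reactants: 7 methyl 4-[(4R)-4-benzyl-2-oxo-1,3-oxazolidin-3-yl]-4-oxobutanoate; 4 2-[(4R)-2,2,4-trimethyl-1,3-dioxolan-4-yl]acetaldehyde
Product: 9 lactone imide (trans γ-lactone O8–C8–C7–C11–C=O with the acyl oxazolidinone on C7), via syn-aldol adduct 8 (not isolated)
Conditions: n-Bu2BOTf, i-Pr2NEt, CH2Cl2, −78 → 0 °C; pH 7 buffer, MeOH, H2O2; then PPTS (cat.), toluene, 60 °C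
Reagents that add atoms: none
Why: Evans boron syn-aldol through the Z-enolate and a Zimmerman–Traxler chair, in which the (R)-benzyl auxiliary sets C7 and C8; the C8 hydroxyl then lactonises onto the methyl ester (syn-aldol gives the trans lactone), which marks O8 apart from the later O6.

Step 6
Reactants: 9 lactone imide
Product: 10 lactone thioester (S-ethyl thioester at C6)
Conditions: EtSH, n-BuLi, THF, 0 °C
Reagents that add atoms: lithium ethanethiolate, [Li+].CC[S-]
Why: Transthioesterification at the exocyclic imide carbonyl by a soft, weakly basic thiolate should spare the lactone and the epimerisable C7 and release the auxiliary.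

Step 7
Reactants: 10 lactone thioester
Product: 11 lactone aldehyde (CHO = C6)
Conditions: Et3SiH, 10% Pd/C, acetone, 23 °C
Reagents that add atoms: none
Why: Fukuyama reduction converts the thioester to the aldehyde under neutral conditions that tolerate lactone and ketal.

Step 8
Reactants: 11 lactone aldehyde
Product: 12 vinyl carbinol lactone (C6–OH)
Conditions: CeCl3, CH2=CHMgBr, THF, −78 °C; AcOH quench at −78 °C
Reagents that add atoms: vinylmagnesium bromide, C=C[Mg]Br
Why: Organocerium 1,2-addition under Felkin–Anh control (C8, the oxygen-bearing, more substituted ring carbon, anti to the nucleophile; C11 inside) should set C6 with its oxygen syn to C11, while the low basicity and the cold quench avoid β-elimination and lactone migration.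

Step 9
Reactants: 12 vinyl carbinol lactone
Product: 13 C6 silyl ether (OTBS)
Conditions: TBSOTf, 2,6-lutidine, CH2Cl2, −78 °C
Reagents that add atoms: tert-butyldimethylsilyl triflate, CC(C)(C)[Si](C)(C)OS(=O)(=O)C(F)(F)F
Why: Silylation of the allylic alcohol blocks O8→O6 translactonisation before enolate chemistry.

Step 10
Reactants: 13 C6 silyl ether
Product: 14 α-hydroxymethyl lactone (CH2OH on C11, trans to the C7 substituent)
Conditions: LDA, THF, −78 °C; CH2O (gas, from cracked paraformaldehyde), −78 → −40 °C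
Reagents that add atoms: formaldehyde, C=O
Why: Lactone-enolate aldol with formaldehyde; the electrophile enters anti to the C7 substituent (α,β-trans rule for β-substituted butyrolactones), which sets C11, and the new carbon is the future C12.

Step 11
Reactants: 14 α-hydroxymethyl lactone
Product: 15 C12 silyl ether (OTBDPS)
Conditions: TBDPSCl, imidazole, DMF, 23 °C
Reagents that add atoms: tert-butyldiphenylsilyl chloride, CC(C)(C)[Si](Cl)(c1ccccc1)c1ccccc1
Why: Silylation of the primary alcohol with an acid-stable, migration-resistant group labels the C12 arm.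

Step 12
Reactants: 15 C12 silyl ether
Product: 16 seco-diol (C8–OH and C13–OH free)
Conditions: LiBH4, MeOH (1 equiv), THF, 0 → 23 °C
Reagents that add atoms: none
Why: Hydride reduction of the lactone turns its carbonyl into the C13 hydroxymethyl and frees O8, so C11 is now a fixed, non-epimerisable centre with two different arms.

Step 13
Reactants: 16 seco-diol
Product: 17 C13 acetate
Conditions: AcCl (1.05 equiv), 2,4,6-collidine, CH2Cl2, −78 °C
Reagents that add atoms: acetyl chloride, CC(Cl)=O
Why: Kinetic acylation should select the primary hydroxyl over the hindered secondary C8–OH.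

Step 14
Reactants: 17 C13 acetate
Product: 18 C8 tiglate
Conditions: tigloyl chloride, pyridine, DMAP, CH2Cl2, 0 → 40 °C
Reagents that add atoms: (E)-2-methylbut-2-enoyl chloride, C/C=C(\C)C(Cl)=O
Why: DMAP-catalysed esterification of the remaining secondary alcohol; the E-acyl group is the stable isomer.

Step 15
Reactants: 18 C8 tiglate
Product: 19 C10,C1-diol
Conditions: AcOH/THF/H2O (3:1:1), 40 °C
Reagents that add atoms: none
Why: Mild acid hydrolysis of the isopropylidene ketal, under which the secondary TBS ether, the TBDPS ether and the esters should survive.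

Step 16
Reactants: 19 C10,C1-diol
Product: 21 α-hydroxy acid (C1 = CO2H), via α-hydroxy aldehyde 20 (not isolated)
Conditions: TEMPO (cat.), PhI(OAc)2, CH2Cl2, 23 °C; then NaClO2, NaH2PO4, 2-methylbut-2-ene, t-BuOH/H2O, 0 °C
Reagents that add atoms: sodium chlorite, [Na+].[O-]Cl=O
Why: TEMPO oxidation of the only primary alcohol (the tertiary C10–OH is inert) followed by Pinnick oxidation, with the alkene scavenger protecting the olefins.

Step 17
Reactants: 21 α-hydroxy acid
Product: 22 C1 S-ethyl thioester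
Conditions: EtSH, DCC, DMAP (cat.), CH2Cl2, 0 → 23 °C
Reagents that add atoms: ethanethiol, CCS
Why: Steglich-type thioesterification of the acid; the tertiary hydroxyl does not compete.

Step 18
Reactants: 22 C1 S-ethyl thioester
Product: 23 C10 acetate
Conditions: Ac2O, Et3N, DMAP, CH2Cl2, 23 → 40 °C
Reagents that add atoms: acetic anhydride, CC(=O)OC(C)=O
Why: DMAP-catalysed acetylation of the tertiary alcohol, done here while it is the only free hydroxyl and before ring and epoxide exist.

Step 19
Reactants: 23 C10 acetate; 24 4-bromo-2-methylbut-1-ene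
Product: 26 seco-diene ketone (C1 ketone with isopropenyl end), via organozinc bromide 25 (not isolated)
Conditions: 24, Zn, LiCl, THF, 50 °C; then 23, PdCl2(PPh3)2 (cat.), toluene, 23 °C
Reagents that add atoms: none
Why: Fukuyama coupling (Pd-catalysed acyl–alkyl coupling of a thioester with an alkylzinc halide) forms the C1 ketone directly and tolerates the esters, the α-acetoxy group and the silyl ethers.

Step 20
Reactants: 26 seco-diene ketone
Product: 27 seco-diene allylic alcohol (C6–OH free)
Conditions: HF·pyridine, pyridine, THF, 0 → 23 °C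
Reagents that add atoms: none
Why: Buffered HF should cleave the secondary TBS ether faster than the primary TBDPS ether, without base and so without acyl migration.

Step 21
Reactants: 27 seco-diene allylic alcohol
Product: 28 (4Z)-cyclodecenol
Conditions: Grubbs II (10 mol %), 1,4-benzoquinone (20 mol %), toluene (0.5 mM), 80 °C
Reagents that add atoms: none
Why: Ring-closing olefin metathesis: the Ru alkylidene loads on the monosubstituted C5 vinyl group (helped by the free allylic C6–OH), engages the 1,1-disubstituted C4 olefin through a metallacyclobutane and releases ethene. The closest known reaction type is RCM of vinyl/isopropenyl dienes to trisubstituted cyclodecenes in ten-membered terpenoid carbocycles. The ring closed is the ten-membered carbocycle C1–C10, by head-to-tail macrocyclising metathesis at C4=C5. No stereocentre is formed; the olefin should be Z because the E-trisubstituted cyclodecene is more strained and the metathesis is reversible, and this geometry later becomes the cis-fused oxirane. The step needs ring closure over oligomerisation (high dilution; the C7 branch point and quaternary C10 favour folded conformers) and chemoselectivity among three olefins, which the substrate secures because the tiglate is a trisubstituted electron-poor olefin inert to the catalyst; benzoquinone suppresses Ru–H isomerisation of the allylic alcohol.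

Step 22
Reactants: 28 (4Z)-cyclodecenol
Product: 29 4α,5α-epoxy alcohol
Conditions: VO(acac)2 (5 mol %), t-BuOOH, CH2Cl2, 0 → 23 °C
Reagents that add atoms: tert-butyl hydroperoxide, CC(C)(C)OO
Why: Hydroxyl-directed vanadium epoxidation: the vanadate ester of the C6 allylic alcohol delivers oxygen to the olefin face syn to O6 (the cis-epoxy alcohol, as known for medium-ring (Z)-cycloalk-2-enols), which sets C4 and C5 and leaves the tiglate untouched.

Step 23
Reactants: 29 4α,5α-epoxy alcohol
Product: 30 epoxy diol (C6–OH and C12–OH free)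
Conditions: TBAF, AcOH (1:1), THF, 23 °C
Reagents that add atoms: none
Why: Acetic-acid-buffered fluoride removes the TBDPS ether without opening the oxirane or moving the acetate between the two C11 arms; the crude diol is used at once.

Step 24
Reactants: 30 epoxy diol
Product: 32 target, via lactol 31 (not isolated)
Conditions: TEMPO (cat.), PhI(OAc)2, CH2Cl2, 23 °C
Reagents that add atoms: none
Why: Oxidative lactonisation: the primary C12 alcohol is oxidised to the aldehyde, the C6–OH traps it as a five-membered lactol, and this is oxidised to the trans-fused γ-lactone under neutral conditions that keep oxirane, esters and α-acetoxy ketone intact.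

**Compound list**
1 | (R)-citramalic acid, (2R)-2-hydroxy-2-methylbutanedioic acid | OC(=O)C[C@@](C)(O)C(=O)O | starting material
2 | (2R)-2-methylbutane-1,2,4-triol | OCC[C@@](C)(O)CO | intermediate
3 | 2-[(4R)-2,2,4-trimethyl-1,3-dioxolan-4-yl]ethanol | OCC[C@]1(C)COC(C)(C)O1 | intermediate
4 | 2-[(4R)-2,2,4-trimethyl-1,3-dioxolan-4-yl]acetaldehyde | O=CC[C@]1(C)COC(C)(C)O1 | intermediate
5 | (4R)-4-benzyl-1,3-oxazolidin-2-one | O=C1N[C@H](Cc2ccccc2)CO1 | starting material
6 | methyl 4-chloro-4-oxobutanoate | COC(=O)CCC(Cl)=O | starting material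
7 | methyl 4-[(4R)-4-benzyl-2-oxo-1,3-oxazolidin-3-yl]-4-oxobutanoate | COC(=O)CCC(=O)N1[C@H](Cc2ccccc2)COC1=O | intermediate
8 | syn-aldol adduct, methyl (3R,4S)-3-[(4R)-4-benzyl-2-oxo-1,3-oxazolidine-3-carbonyl]-4-hydroxy-5-[(4R)-2,2,4-trimethyl-1,3-dioxolan-4-yl]pentanoate | COC(=O)C[C@H]([C@@H](O)C[C@]1(C)COC(C)(C)O1)C(=O)N1[C@H](Cc2ccccc2)COC1=O | intermediate (not isolated)
9 | lactone imide, (4R)-4-benzyl-3-[(2S,3R)-5-oxo-2-{[(4R)-2,2,4-trimethyl-1,3-dioxolan-4-yl]methyl}oxolane-3-carbonyl]-1,3-oxazolidin-2-one | O=C1C[C@@H](C(=O)N3[C@H](Cc4ccccc4)COC3=O)[C@H](C[C@]2(C)COC(C)(C)O2)O1 | intermediate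
10 | lactone thioester, S-ethyl (2S,3R)-5-oxo-2-{[(4R)-2,2,4-trimethyl-1,3-dioxolan-4-yl]methyl}oxolane-3-carbothioate | O=C1C[C@@H](C(=O)SCC)[C@H](C[C@]2(C)COC(C)(C)O2)O1 | intermediate
11 | lactone aldehyde, (2S,3R)-5-oxo-2-{[(4R)-2,2,4-trimethyl-1,3-dioxolan-4-yl]methyl}oxolane-3-carbaldehyde | O=C1C[C@@H](C=O)[C@H](C[C@]2(C)COC(C)(C)O2)O1 | intermediate
12 | vinyl carbinol lactone, (4S,5S)-4-[(1R)-1-hydroxyprop-2-en-1-yl]-5-{[(4R)-2,2,4-trimethyl-1,3-dioxolan-4-yl]methyl}oxolan-2-one | O=C1C[C@@H]([C@@H](C=C)O)[C@H](C[C@]2(C)COC(C)(C)O2)O1 | intermediate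
13 | C6 silyl ether, the O-TBS ether of 12 | O=C1C[C@@H]([C@@H](C=C)O[Si](C)(C)C(C)(C)C)[C@H](C[C@]2(C)COC(C)(C)O2)O1 | intermediate
14 | α-hydroxymethyl lactone, 13 with CH2OH on the lactone α-carbon (C11) trans to the C7 substituent | O=C1[C@H](CO)[C@@H]([C@@H](C=C)O[Si](C)(C)C(C)(C)C)[C@H](C[C@]2(C)COC(C)(C)O2)O1 | intermediate
15 | C12 silyl ether, the primary O-TBDPS ether of 14 | O=C1[C@H](CO[Si](c3ccccc3)(c3ccccc3)C(C)(C)C)[C@@H]([C@@H](C=C)O[Si](C)(C)C(C)(C)C)[C@H](C[C@]2(C)COC(C)(C)O2)O1 | intermediate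
16 | seco-diol, open chain with C13–OH and C8–OH free, C12–OTBDPS, C6–OTBS, C10/C1 acetonide | OC[C@H](CO[Si](c1ccccc1)(c1ccccc1)C(C)(C)C)[C@@H]([C@@H](C=C)O[Si](C)(C)C(C)(C)C)[C@@H](O)C[C@]1(C)COC(C)(C)O1 | intermediate
17 | C13 acetate of 16 | CC(=O)OC[C@H](CO[Si](c1ccccc1)(c1ccccc1)C(C)(C)C)[C@@H]([C@@H](C=C)O[Si](C)(C)C(C)(C)C)[C@@H](O)C[C@]1(C)COC(C)(C)O1 | intermediate
18 | C8 tiglate of 17 | CC(=O)OC[C@H](CO[Si](c1ccccc1)(c1ccccc1)C(C)(C)C)[C@@H]([C@@H](C=C)O[Si](C)(C)C(C)(C)C)[C@@H](OC(=O)/C(C)=C/C)C[C@]1(C)COC(C)(C)O1 | intermediate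
19 | C10,C1-diol, 18 without the acetonide | CC(=O)OC[C@H](CO[Si](c1ccccc1)(c1ccccc1)C(C)(C)C)[C@@H]([C@@H](C=C)O[Si](C)(C)C(C)(C)C)[C@@H](OC(=O)/C(C)=C/C)C[C@@](C)(O)CO | intermediate
20 | α-hydroxy aldehyde, 19 with C1 as CHO | CC(=O)OC[C@H](CO[Si](c1ccccc1)(c1ccccc1)C(C)(C)C)[C@@H]([C@@H](C=C)O[Si](C)(C)C(C)(C)C)[C@@H](OC(=O)/C(C)=C/C)C[C@@](C)(O)C=O | intermediate (not isolated)
21 | α-hydroxy acid, 19 with C1 as CO2H | CC(=O)OC[C@H](CO[Si](c1ccccc1)(c1ccccc1)C(C)(C)C)[C@@H]([C@@H](C=C)O[Si](C)(C)C(C)(C)C)[C@@H](OC(=O)/C(C)=C/C)C[C@@](C)(O)C(=O)O | intermediate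
22 | C1 S-ethyl thioester of 21 | CC(=O)OC[C@H](CO[Si](c1ccccc1)(c1ccccc1)C(C)(C)C)[C@@H]([C@@H](C=C)O[Si](C)(C)C(C)(C)C)[C@@H](OC(=O)/C(C)=C/C)C[C@@](C)(O)C(=O)SCC | intermediate
23 | C10 acetate of 22 | CC(=O)OC[C@H](CO[Si](c1ccccc1)(c1ccccc1)C(C)(C)C)[C@@H]([C@@H](C=C)O[Si](C)(C)C(C)(C)C)[C@@H](OC(=O)/C(C)=C/C)C[C@@](C)(OC(C)=O)C(=O)SCC | intermediate
24 | 4-bromo-2-methylbut-1-ene | C=C(C)CCBr | starting material
25 | (3-methylbut-3-en-1-yl)zinc bromide | C=C(C)CC[Zn]Br | intermediate (not isolated)
26 | seco-diene ketone, C1 ketone carrying the CH2CH2C(CH3)=CH2 chain, C6–OTBS, C12–OTBDPS | CC(=O)OC[C@H](CO[Si](c1ccccc1)(c1ccccc1)C(C)(C)C)[C@@H]([C@@H](C=C)O[Si](C)(C)C(C)(C)C)[C@@H](OC(=O)/C(C)=C/C)C[C@@](C)(OC(C)=O)C(=O)CCC(C)=C | intermediate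
27 | seco-diene allylic alcohol, 26 with C6–OH free | CC(=O)OC[C@H](CO[Si](c1ccccc1)(c1ccccc1)C(C)(C)C)[C@@H]([C@@H](C=C)O)[C@@H](OC(=O)/C(C)=C/C)C[C@@](C)(OC(C)=O)C(=O)CCC(C)=C | intermediate
28 | (4Z)-cyclodecenol, ten-membered ring with Z-C4=C5, C6–OH, 8-tiglate, 10-acetate, 1-ketone, side chain CH(CH2OAc)(CH2OTBDPS) on C7 | CC(=O)OC[C@H](CO[Si](c2ccccc2)(c2ccccc2)C(C)(C)C)[C@H]1[C@H](O)/C=C(C)\CCC(=O)[C@](C)(OC(C)=O)C[C@@H]1OC(=O)/C(C)=C/C | intermediate
29 | 4α,5α-epoxy alcohol, the cis-oxirane of 28 syn to C6–OH | CC(=O)OC[C@H](CO[Si](c3ccccc3)(c3ccccc3)C(C)(C)C)[C@H]1[C@H](O)[C@@H]2O[C@]2(C)CCC(=O)[C@](C)(OC(C)=O)C[C@@H]1OC(=O)/C(C)=C/C | intermediate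
30 | epoxy diol, 29 with C12–OH free | CC(=O)OC[C@H](CO)[C@H]1[C@H](O)[C@@H]2O[C@]2(C)CCC(=O)[C@](C)(OC(C)=O)C[C@@H]1OC(=O)/C(C)=C/C | intermediate
31 | lactol, the 12-hydroxy-6,12-hemiacetal of the target (either C12 epimer) | C/C=C(\C)C(=O)O[C@H]1C[C@@](C)(OC(C)=O)C(=O)CC[C@@]2(C)O[C@H]2[C@H]2OC(O)[C@@H](COC(C)=O)[C@@H]21 | intermediate (not isolated)
32 | CNP0305680.1, 10α,13-diacetoxy-4α,5α-epoxy-1-oxo-8α-tigloyloxy-11βH-germacran-6α,12-olide | C/C=C(\C)C(=O)O[C@H]1C[C@@](C)(OC(C)=O)C(=O)CC[C@@]2(C)O[C@H]2[C@H]2OC(=O)[C@@H](COC(C)=O)[C@@H]21 | target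

**Count and risks**
Total: 24 steps. Longest linear sequence: 23 steps (steps 1–3 and 5–24; step 4 makes side fragment 7).

Most likely to fail:

1. Step 21 (ring-closing metathesis). The open chain may oligomerise, the hindered 1,1-disubstituted olefin may react too slowly, or some E-olefin may form.

2. Step 8 (vinyl addition). Facial selectivity at the aldehyde may be poor, or the β-acyloxy aldehyde may lose the lactone oxygen by base-induced elimination. The fallback sets out from 10 and returns at 13. Pd/Cu-catalysed coupling of the thioester with trimethylsilylacetylene (PdCl2(dppf), tri(2-furyl)phosphine, CuI, Et3N, DMF) gives the alkynyl ketone F1. Noyori transfer hydrogenation (RuCl(p-cymene)[(S,S)-TsDPEN], i-PrOH) should set C6 under reagent control to give the propargylic alcohol F2. TBSOTf/2,6-lutidine gives the silyl ether F3, K2CO3/MeOH at 0 °C removes the C-silyl group to give the terminal alkyne F4, and Lindlar semihydrogenation gives 13.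

3. Step 22 (directed epoxidation). A ten-membered ring is less biased than the eight- and nine-membered cycloalkenols, so facial selectivity may be low or reversed. The fallback sets out from 28 and returns at 29. NBS in aqueous THF forms the bromonium ion on the exposed face and water opens it at the tertiary C4 to give the bromohydrin F5. Ag2O then closes the oxirane by backside displacement at C5, which puts the oxygen on the face opposite to the one an external electrophile attacks.

Further compounds
F1 | step 8 | alkynyl ketone, lactone of 10 with C6 as C(=O)C≡C–SiMe3 | O=C1C[C@@H](C(=O)C#C[Si](C)(C)C)[C@H](C[C@]2(C)COC(C)(C)O2)O1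
F2 | step 8 | propargylic alcohol, (6S)-carbinol from F1 | O=C1C[C@@H]([C@H](O)C#C[Si](C)(C)C)[C@H](C[C@]2(C)COC(C)(C)O2)O1
F3 | step 8 | O-TBS ether of F2 | O=C1C[C@@H]([C@H](O[Si](C)(C)C(C)(C)C)C#C[Si](C)(C)C)[C@H](C[C@]2(C)COC(C)(C)O2)O1
F4 | step 8 | terminal alkyne, F3 without the C-silyl group | O=C1C[C@@H]([C@H](O[Si](C)(C)C(C)(C)C)C#C)[C@H](C[C@]2(C)COC(C)(C)O2)O1
F5 | step 22 | bromohydrin, 28 with C4–OH (α) and C5–Br (β) | CC(=O)OC[C@H](CO[Si](c2ccccc2)(c2ccccc2)C(C)(C)C)[C@H]1[C@H](O)[C@@H](Br)[C@](C)(O)CCC(=O)[C@](C)(OC(C)=O)C[C@@H]1OC(=O)/C(C)=C/C
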